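**Retrosynthetic overview**
- Feature: in target 11 the ether oxygen sits on C4 of ring A, para to C1–OH, and on C1' of ring B, ortho to C2'–OH, with C5'–OH para to C2'–OH. This is the pattern left when a catechol spiroketal at C4 of a 1,4-dioxygenated six-membered ring opens its C4–O2' bond as ring A aromatizes.
- 11 ⇒ bromo triol 9: the five C–Br bonds at C2, C6, C3', C4' and C6' each lie ortho to a hydroxyl and come from electrophilic bromination, with ring B levelled to the hydroquinone at the end. 9 ⇒ ketone 7 by Dakin exchange of the C5' acetyl group for C5'–OH.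
- 7 ⇒ spirodienone 5: HBr delivers bromide to the carbon next to the spiro centre (the future C5), ring A aromatizes and C4–O2' breaks. The one bromine that no hydroxyl directs is thus placed before ring A is aromatic, and C3–H stays as the only unsubstituted carbon.
- 5 ⇒ spiroketal ketone 3 by twofold dehydrogenation; 3 ⇒ cyclohexane-1,4-dione 1 + 3,4-dihydroxyacetophenone 2 by ketalization (O1'–C4 kept, O2'–C4 temporary).
- Ring order: ring B is bought; the spiro dioxole ring closes in step 1 and opens in step 3; carbocycle A is bought saturated and becomes aromatic in step 3.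

Key step: step 1

Remark: the target has no stereocentre and rotation about both aryl–oxygen bonds is taken as free, so nothing stereochemical has to be set; Br2, HBr and H2O2 are treated as reagents and carry no compound number.

**Step 1**
Reactants: 1 cyclohexane-1,4-dione; 2 3,4-dihydroxyacetophenone
Product: 3 5-acetylspiro[1,3-benzodioxole-2,1'-cyclohexan]-4'-one
Conditions: 1 (3 equiv), p-TsOH·H2O (5 mol %), toluene, reflux, Dean–Stark trap
Reagents that add atoms: none
Why: Acid protonates one carbonyl of 1, a catechol hydroxyl of 2 adds, water leaves to give an aryloxy-stabilised oxocarbenium ion at the future C4, and the neighbouring phenol closes on it. The closest known reaction type is acid-catalysed catechol ketal (2,2-disubstituted 1,3-benzodioxole) formation from cyclohexanones with azeotropic removal of water. The five-membered dioxole ring closes by 5-endo-trig attack of the second phenolic oxygen on the oxocarbenium carbon, the usual course of 1,3-dioxolane formation. No stereocentre arises, because the spiro carbon carries two identical ring arms. The step needs mono- over bis-ketalization and reaction at a ketone of 1 and not at the acetyl group of 2; the threefold excess of 1 (water-soluble, washed out) should secure the first, and the lower electrophilicity of the conjugated aryl ketone the second. The two carbonyls of 1 are equivalent, so there is no regiochemical question.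

**Step 2**
Reactants: 3 5-acetylspiro[1,3-benzodioxole-2,1'-cyclohexan]-4'-one
Product: 5 5-acetylspiro[1,3-benzodioxole-2,1'-cyclohexa-2',5'-dien]-4'-one, via mono-enone 4 (not isolated)
Conditions: 2-iodoxybenzoic acid (4 equiv), DMSO, 80 °C
Reagents that add atoms: none
Why: Twofold α,β-dehydrogenation of a ketone by 2-iodoxybenzoic acid (the enol is taken up by pentavalent iodine and the β-hydrogen is lost with the iodine species) should give the cross-conjugated dienone, which cannot tautomerize to a phenol because the spiro carbon is quaternary, while the acetyl group has no β-hydrogen and the aryl ketal is untouched.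

**Step 3**
Reactants: 5 5-acetylspiro[1,3-benzodioxole-2,1'-cyclohexa-2',5'-dien]-4'-one
Product: 7 1-[3-(2-bromo-4-hydroxyphenoxy)-4-hydroxyphenyl]ethan-1-one, via bromo enone adduct 6 (not isolated)
Conditions: HBr (33% in AcOH, 3 equiv), CH2Cl2, 0 → 20 °C
Reagents that add atoms: hydrogen bromide, Br
Why: Proposed new method: protonation of the dienone carbonyl should let bromide add in conjugate fashion to the carbon next to the spiro centre (the two such carbons are equivalent), reversibly giving adduct 6; the enol of 6 is a cyclohexa-1,3-diene whose C4–O bond ionises under acid to an oxygen-stabilised arenium ion, the same Wheland intermediate that bromination ortho to the ether would give, and loss of the proton from the bromine-bearing carbon aromatizes ring A; the bond to the oxygen para to the acetyl group should be the one that breaks, because that phenol is the better leaving group and the oxygen left on C4 (meta to acetyl) is the better donor, and since the addition is reversible both diastereomers of 6 can drain through this channel; the closest known reaction types are the addition of HBr to p-benzoquinone to give bromohydroquinone and the Michael addition of stabilised nucleophiles to quinone monoketals with loss of alcohol on aromatization.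

**Step 4**
Reactants: 7 1-[3-(2-bromo-4-hydroxyphenoxy)-4-hydroxyphenyl]ethan-1-one
Product: 9 2-(2-bromo-4-hydroxyphenoxy)benzene-1,4-diol, via aryl acetate 8 (not isolated)
Conditions: H2O2 (30% aq., 1.3 equiv), NaOH (2 M aq., 3 equiv), THF, 0 → 20 °C, argon; then 1 M HCl
Reagents that add atoms: hydrogen peroxide, OO
Why: Dakin oxidation: hydroperoxide adds to the ketone, the aryl group bearing a phenoxide para to the carbonyl carbon migrates to oxygen to give acetate 8, and the alkaline medium saponifies it, as is known for 4-hydroxy-3-alkoxyacetophenones; the aryl bromide and the diaryl ether are inert.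

**Step 5**
Reactants: 9 2-(2-bromo-4-hydroxyphenoxy)benzene-1,4-diol
Product: 11 2,3,5-tribromo-6-(2,3,5-tribromo-4-hydroxyphenoxy)benzene-1,4-diol, via hexabromoquinone 10 (not isolated)
Conditions: Br2 (7 equiv), AcOH, 20 → 50 °C; then aq. Na2S2O4, EtOAc, 20 °C
Reagents that add atoms: bromine, BrBr
Why: Electrophilic bromination ortho to phenolic hydroxyls should fill C2 and C6 of ring A and all three free positions of hydroquinone ring B (C3', C4', C6'), in the manner of the hydroquinone-to-bromanil bromination, with excess Br2 taking ring B to quinone 10; C3–H, meta to C1–OH and to C5–Br and ortho to an ether oxygen that is by then part of a quinone, should stay untouched, and dithionite reduction returns the hydroquinone.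

**Compound list**
1 | cyclohexane-1,4-dione | O=C1CCC(=O)CC1 | starting material
2 | 3,4-dihydroxyacetophenone (1-(3,4-dihydroxyphenyl)ethan-1-one) | CC(=O)c1ccc(O)c(O)c1 | starting material
3 | 5-acetylspiro[1,3-benzodioxole-2,1'-cyclohexan]-4'-one | CC(=O)c1ccc2OC3(CCC(=O)CC3)Oc2c1 | intermediate
4 | 5-acetylspiro[1,3-benzodioxole-2,1'-cyclohex-2'-en]-4'-one (racemic, not isolated) | CC(=O)c1ccc2OC3(CCC(=O)C=C3)Oc2c1 | intermediate
5 | 5-acetylspiro[1,3-benzodioxole-2,1'-cyclohexa-2',5'-dien]-4'-one | CC(=O)c1ccc2OC3(C=CC(=O)C=C3)Oc2c1 | intermediate
6 | 5-acetyl-6'-bromospiro[1,3-benzodioxole-2,1'-cyclohex-2'-en]-4'-one (keto form of the HBr adduct, mixture of racemic diastereomers, both stereocentres lost in the same step, not isolated) | CC(=O)c1ccc2OC3(C=CC(=O)CC3Br)Oc2c1 | intermediate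
7 | 1-[3-(2-bromo-4-hydroxyphenoxy)-4-hydroxyphenyl]ethan-1-one | CC(=O)c1ccc(O)c(Oc2ccc(O)cc2Br)c1 | intermediate
8 | 3-(2-bromo-4-hydroxyphenoxy)-4-hydroxyphenyl acetate (not isolated) | CC(=O)Oc1ccc(O)c(Oc2ccc(O)cc2Br)c1 | intermediate
9 | 2-(2-bromo-4-hydroxyphenoxy)benzene-1,4-diol | Oc1ccc(O)c(Oc2ccc(O)cc2Br)c1 | intermediate
10 | 2,3,5-tribromo-6-(2,3,5-tribromo-4-hydroxyphenoxy)cyclohexa-2,5-diene-1,4-dione (not isolated) | O=C1C(Br)=C(Br)C(=O)C(Oc2cc(Br)c(O)c(Br)c2Br)=C1Br | intermediate
11 | 2,3,5-tribromo-6-(2,3,5-tribromo-4-hydroxyphenoxy)benzene-1,4-diol | Oc1c(Br)cc(Oc2c(O)c(Br)c(Br)c(O)c2Br)c(Br)c1Br | target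

**Totals**
Total step count: 5. Longest linear sequence: 5 steps (from 1 or 2 to 11).

**Steps most likely to fail**

Step 3 (Proposed new method). Bromide delivery may take another course: if ionisation of the ketal outruns conjugate addition, bromide enters next to the carbonyl carbon and ends ortho to C1–OH, or the C4–O1' bond opens in place of C4–O2'. An isomer from the wrong C–O opening should be separable by chromatography. The fallback uses known chemistry, sets out from 5 and comes back at 11. Dienone 5 is reduced with Zn dust and aqueous NH4Cl in THF, the known reductive aromatization of 4,4-dioxygenated cyclohexadienones, which expels the phenoxide para to acetyl and gives 1-[4-hydroxy-3-(4-hydroxyphenoxy)phenyl]ethan-1-one F1. Dakin oxidation (H2O2, NaOH) through 4-hydroxy-3-(4-hydroxyphenoxy)phenyl acetate F2 gives 2-(4-hydroxyphenoxy)benzene-1,4-diol F3. Methylation (Me2SO4, K2CO3, acetone) gives 1,4-dimethoxy-2-(4-methoxyphenoxy)benzene F4, so that bromine cannot oxidise ring B. Excess Br2 with Fe powder should then brominate ring B at its three positions and ring A at both carbons ortho to methoxy and one carbon ortho to the ether, the meta bromines holding back the last carbon, to give 1,2,4-tribromo-3,6-dimethoxy-5-(2,3,5-tribromo-4-methoxyphenoxy)benzene F5. BBr3 in CH2Cl2 cleaves the three methyl ethers to 11.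

Step 5. The slowest of the five substitutions sets how long an aryloxy-substituted bromoquinone must stand in bromine and HBr; displacement of the aryloxy group from the quinone ring or ipso attack at C4 of ring A can then cut the ether, and ring B may stop short of full bromination. The fallback sets out from 7 and comes back at 10. Ketone 7 is brominated first at the three carbons ortho to its free hydroxyls (Br2, 3 equiv, NaOAc, AcOH, 0 °C; buffered and cold so that the acetyl group does not enolise) to give 1-[3-bromo-4-hydroxy-5-(2,3,5-tribromo-4-hydroxyphenoxy)phenyl]ethan-1-one F6. Dakin oxidation through 3-bromo-4-hydroxy-5-(2,3,5-tribromo-4-hydroxyphenoxy)phenyl acetate F7 gives 2-bromo-6-(2,3,5-tribromo-4-hydroxyphenoxy)benzene-1,4-diol F8, in which ring A is complete and only C4' and C6' remain. A short treatment with Br2 (3 equiv) in AcOH at 20 °C should then reach quinone 10, which is reduced as in step 5.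

Step 4. Over-oxidation: the hydroquinone that forms is oxidised more easily than the methyl ketone is attacked, so alkaline peroxide can carry it on to the quinone and to ring-cleavage products. The fallback sets out from 7 and comes back at 9. Both phenols are capped (MeI, K2CO3, DMF) to give 1-[3-(2-bromo-4-methoxyphenoxy)-4-methoxyphenyl]ethan-1-one F9. Baeyer–Villiger oxidation with mCPBA (NaHCO3, CH2Cl2), in which the para-methoxyaryl group migrates, gives 3-(2-bromo-4-methoxyphenoxy)-4-methoxyphenyl acetate F10, an ester that peracid does not oxidise further. BBr3 in CH2Cl2 followed by a methanol quench cleaves both methyl ethers and the acetate to 9 under non-oxidising conditions.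

**Further compounds**
F1 | step 3 | 1-[4-hydroxy-3-(4-hydroxyphenoxy)phenyl]ethan-1-one | CC(=O)c1ccc(O)c(Oc2ccc(O)cc2)c1
F2 | step 3 | 4-hydroxy-3-(4-hydroxyphenoxy)phenyl acetate | CC(=O)Oc1ccc(O)c(Oc2ccc(O)cc2)c1
F3 | step 3 | 2-(4-hydroxyphenoxy)benzene-1,4-diol | Oc1ccc(Oc2cc(O)ccc2O)cc1
F4 | step 3 | 1,4-dimethoxy-2-(4-methoxyphenoxy)benzene | COc1ccc(Oc2cc(OC)ccc2OC)cc1
F5 | step 3 | 1,2,4-tribromo-3,6-dimethoxy-5-(2,3,5-tribromo-4-methoxyphenoxy)benzene | COc1c(Br)cc(Oc2c(OC)c(Br)c(Br)c(OC)c2Br)c(Br)c1Br
F6 | step 5 | 1-[3-bromo-4-hydroxy-5-(2,3,5-tribromo-4-hydroxyphenoxy)phenyl]ethan-1-one | CC(=O)c1cc(Br)c(O)c(Oc2cc(Br)c(O)c(Br)c2Br)c1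
F7 | step 5 | 3-bromo-4-hydroxy-5-(2,3,5-tribromo-4-hydroxyphenoxy)phenyl acetate | CC(=O)Oc1cc(Br)c(O)c(Oc2cc(Br)c(O)c(Br)c2Br)c1
F8 | step 5 | 2-bromo-6-(2,3,5-tribromo-4-hydroxyphenoxy)benzene-1,4-diol | Oc1cc(Br)c(O)c(Oc2cc(Br)c(O)c(Br)c2Br)c1
F9 | step 4 | 1-[3-(2-bromo-4-methoxyphenoxy)-4-methoxyphenyl]ethan-1-one | CC(=O)c1ccc(OC)c(Oc2ccc(OC)cc2Br)c1
F10 | step 4 | 3-(2-bromo-4-methoxyphenoxy)-4-methoxyphenyl acetate | CC(=O)Oc1ccc(OC)c(Oc2ccc(OC)cc2Br)c1
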